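## Plan

- **Cuts:** Going backwards, the four phenolic O–H groups become O–CH3 and the C3–Br and C6–Br bonds of each ring become C–H. Both aryl C1–CH2 bonds are then cut at once.
- **Enabling feature:** Outside the two benzene rings there are only two C–C bonds, the C1(ring)–CH2 bond on each side, and each lies para to the ring oxygen on C4. The five-atom bridge CH2–NH–C(=O)–NH–CH2 is N,N'-bis(hydroxymethyl)urea 2 without its two OH groups, and the C2 bromine identifies the arene as 4-bromoveratrole 1.
- **Forward order:** No ring is built, since both benzene rings are bought. One two-directional amidoalkylation joins arene, bridge and arene; four C–Br bonds are then added and four O–CH3 bonds are cleaved.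
- **Stereochemistry:** The target has no stereocentre, stereogenic axis or configured double bond, so there is nothing to set or protect.

Key step: step 1

Remark: the compound is achiral, so its constitution alone defines the target.

## Route

Step 1
Reactants: 1 4-bromoveratrole (4-bromo-1,2-dimethoxybenzene; two molecules enter, used in excess); 2 N,N'-bis(hydroxymethyl)urea
Product: 6 N,N'-bis(2-bromo-4,5-dimethoxybenzyl)urea, via first N-acyliminium ion 3 (not isolated), via mono-benzylated methylolurea 4 (not isolated), via second N-acyliminium ion 5 (not isolated)
Conditions: 1 (3 equiv), MeSO3H–AcOH (1:3), 2 added in portions at 10 °C, then rt; ice-water, filter, wash out excess 1 with Et2O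
Reagents that add atoms: none
Why: The acid ionises one N–CH2OH end of 2 to the N-acyliminium ion 3, which attacks C5 of 1 in an SEAr to give 4, and the other end repeats this through 5, so both aryl–CH2 bonds and all fifteen carbons of the target skeleton are in place after one operation. The reaction type is the Tscherniac–Einhorn amidoalkylation in its ureidoalkylation form, known for N-hydroxymethyl amides and ureas with phenols and phenol ethers in strong protic acids. No ring is closed and no stereocentre arises. The selectivity needed is that of site, and the substrate secures it: C5 is the only free position para to a methoxy group because the bromine occupies the other one (C4), C3 and C6 are only ortho-activated and more crowded, and bromination and chloromethylation of 1 are known to go to C5. C-alkylation is favoured over N-alkylation by keeping 2 dilute against an excess of 1, and by the fact that N–CH2–N links re-ionise in this medium whereas the aryl–CH2 bond does not. Because the bromine ends up ortho to the new CH2 group, 6 has no strongly activated ring position left and a less easily ionised benzylic C–N bond, which should curb further alkylation and the ring-forming oligomerisation that plain veratrole shows with formaldehyde equivalents.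

Step 2
Reactants: 6 N,N'-bis(2-bromo-4,5-dimethoxybenzyl)urea; 7 bromine
Product: 8 N,N'-bis(2,3,6-tribromo-4,5-dimethoxybenzyl)urea
Conditions: Br2 (10 equiv), Fe powder (cat.), AcOH–CHCl3, rt → 60 °C, dark; aq NaHSO3
Reagents that add atoms: bromine 7, BrBr
Why: Electrophilic aromatic bromination: the only ring C–H bonds left (C3–H and C6–H of each ring) each lie ortho to a methoxy group, iron(III) bromide formed in situ supplies the extra electrophilicity that exhaustive bromination of veratroles and 3,4-dimethoxytoluenes is known to need, the urea and the ethers tolerate Br2/HBr, and any N–Br formed at the urea is reduced back to N–H by the bisulfite wash.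

Step 3
Reactants: 8 N,N'-bis(2,3,6-tribromo-4,5-dimethoxybenzyl)urea
Product: 10 N,N'-bis(2,3,6-tribromo-4,5-dihydroxybenzyl)urea (target), via bis(bromoboronate) ester 9 (not isolated)
Conditions: BBr3 (8 equiv), CH2Cl2, −78 °C → rt; ice-water
Reagents that add atoms: none
Why: BBr3 cleavage of aryl methyl ethers: boron binds each ether oxygen and bromide removes the methyl group by SN2, the two neighbouring oxygens of each ring end up in the cyclic bromoboronate 9 that water hydrolyses to the catechol, the three bromines per ring disfavour benzylic ionisation so the CH2–N bonds should hold, and water rather than an alcohol is used for the quench to avoid benzylic solvolysis.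

## Compound list

1 | 4-bromoveratrole (4-bromo-1,2-dimethoxybenzene) | COc1ccc(Br)cc1OC | starting material
2 | N,N'-bis(hydroxymethyl)urea (dimethylolurea) | O=C(NCO)NCO | starting material
3 | N-[(hydroxymethyl)carbamoyl]methaniminium ion | C=[NH+]C(=O)NCO | intermediate
4 | N-(2-bromo-4,5-dimethoxybenzyl)-N'-(hydroxymethyl)urea | O=C(NCO)NCc1cc(OC)c(OC)cc1Br | intermediate
5 | N-[(2-bromo-4,5-dimethoxybenzyl)carbamoyl]methaniminium ion | C=[NH+]C(=O)NCc1cc(OC)c(OC)cc1Br | intermediate
6 | N,N'-bis(2-bromo-4,5-dimethoxybenzyl)urea | O=C(NCc1cc(OC)c(OC)cc1Br)NCc1cc(OC)c(OC)cc1Br | intermediate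
7 | bromine | BrBr | starting material
8 | N,N'-bis(2,3,6-tribromo-4,5-dimethoxybenzyl)urea | O=C(NCc1c(Br)c(OC)c(OC)c(Br)c1Br)NCc1c(Br)c(OC)c(OC)c(Br)c1Br | intermediate
9 | N,N'-bis[(2,4,6,7-tetrabromo-1,3,2-benzodioxaborol-5-yl)methyl]urea | O=C(NCc1c(Br)c2OB(Br)Oc2c(Br)c1Br)NCc1c(Br)c2OB(Br)Oc2c(Br)c1Br | intermediate
10 | N,N'-bis(2,3,6-tribromo-4,5-dihydroxybenzyl)urea | O=C(NCc1c(Br)c(O)c(O)c(Br)c1Br)NCc1c(Br)c(O)c(O)c(Br)c1Br | target

## Step count and risks

Total step count: 3. Longest linear sequence: 3.

**Step 1 (highest risk).**
- Urea N–H groups may intercept the iminium ions faster than the bromine-deactivated arene does, which leads to resin formation.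
- 2 may shed formaldehyde, and benzylic C–N bonds already formed may re-ionise and alkylate the excess arene.
- 5 may close a seven-membered ring onto C6 of its own arene, or the reaction may stop after one arm.

The fallback gives up the two-directional mode but keeps the amidoalkylation at C5, and it sets out from 1. N-(Hydroxymethyl)phthalimide is a one-ended reagent without N–H, so it cannot condense with itself; in MeSO3H it should give N-(2-bromo-4,5-dimethoxybenzyl)phthalimide F1. Hydrazine hydrate in refluxing EtOH (Ing–Manske) frees 2-bromo-4,5-dimethoxybenzylamine F2. Half an equivalent of 1,1'-carbonyldiimidazole in THF turns part of F2 into N-(2-bromo-4,5-dimethoxybenzyl)imidazole-1-carboxamide F3. The rest of F2 takes this up, and the route is rejoined at 6.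

**Step 2.**
- The bromination may stall once each methoxy group is flanked on both sides and twisted out of conjugation.
- Forcing it invites ipso attack at C1 with loss of the ureidomethyl arm, and oxidation of the benzylic CH2 by way of N-bromination.

The fallback reverses unmasking and halogenation and sets out from 6. BBr3 in CH2Cl2 gives N,N'-bis[(2,6-dibromo-1,3,2-benzodioxaborol-5-yl)methyl]urea F4. Water hydrolyses this to N,N'-bis(2-bromo-4,5-dihydroxybenzyl)urea F5. The free hydroxyl groups activate far more strongly and cannot be twisted out of conjugation. Four equivalents of Br2 in AcOH at rt without a catalyst should therefore fill C3 and C6 of both rings, as in the exhaustive bromination of catechol and 4-alkylcatechols. The fallback comes back at 10.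

**Step 3.**
- Boron bound to the urea oxygen may turn the urea into a leaving group, so that the benzylic C–N bond ionises or is displaced by bromide.
- The cleavage may stop short if boron complexes precipitate.

The fallback avoids ethers altogether, so no ether cleavage is ever run in the presence of the C–N bonds, and it sets out from 2. Commercial 4-bromocatechol (Oc1ccc(Br)cc1O), used in excess, replaces 1 in the same linchpin amidoalkylation. Phenols are the classical partners of methylol ureas, so CF3CO2H at rt should be acidic enough. C5 is again the only free position para to a ring oxygen. The reaction passes through N-(2-bromo-4,5-dihydroxybenzyl)-N'-(hydroxymethyl)urea F6 to N,N'-bis(2-bromo-4,5-dihydroxybenzyl)urea F5. Br2 (four equivalents) in AcOH at rt then brings the sequence back at 10.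

## Further compounds

F1 | step 1 | N-(2-bromo-4,5-dimethoxybenzyl)phthalimide | O=C1c2ccccc2C(=O)N1Cc1cc(OC)c(OC)cc1Br
F2 | step 1 | 2-bromo-4,5-dimethoxybenzylamine | NCc1cc(OC)c(OC)cc1Br
F3 | step 1 | N-(2-bromo-4,5-dimethoxybenzyl)imidazole-1-carboxamide | O=C(NCc1cc(OC)c(OC)cc1Br)n1ccnc1
F4 | step 2 | N,N'-bis[(2,6-dibromo-1,3,2-benzodioxaborol-5-yl)methyl]urea | O=C(NCc1cc2OB(Br)Oc2cc1Br)NCc1cc2OB(Br)Oc2cc1Br
F5 | step 2 | N,N'-bis(2-bromo-4,5-dihydroxybenzyl)urea | O=C(NCc1cc(O)c(O)cc1Br)NCc1cc(O)c(O)cc1Br
F6 | step 3 | N-(2-bromo-4,5-dihydroxybenzyl)-N'-(hydroxymethyl)urea | O=C(NCO)NCc1cc(O)c(O)cc1Br
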